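**Plan**

- Retrosynthetic cuts, in order: C1′–C2′ is desaturated (the alkene is erased at the end by hydrogenation, together with the O6 benzyl group); O1–C2 of the pyran ring is cut in the SN2′ sense to an E‑C2=C1′ alkene with a stereogenic C2′–OH; then C1′–C2′ (alkenyllithium + C15 Weinreb amide), C2–CH3 (methylalumination of an aryl butyne) and C4a–C4/O1–acyl (hydroquinone + acrylic acid).
- Forward order: the chain C2′–C13′ is made first (steps 1–3); the arene is bought, and a temporary δ‑lactone ring (steps 4–6) installs C4–C3 and tells O1 from O6 before it is opened to a butynylphenol (step 7); arene and chain are joined at C1′–C2′ (step 10); the pyran ring of the target closes only in step 13.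
- Stereochemistry: C4′ and C8′ arise together by catalyst‑controlled Ir hydrogenation of the two E‑trisubstituted alkenes of farnesol; the C2′ carbinol by CBS reduction; C2 by 1,3‑chirality transfer from C2′ in the ring closure, after which C2′ is no longer stereogenic.
- Enabling feature: C2 is a ring tertiary‑ether carbon bonded to O1 (on C8a) whose exocyclic neighbours C1′ and C2′ are plain methylenes, so an alkene and a hydroxyl leaving group can be placed there and removed without trace, and O1 reaches C2 through a six‑membered (6‑exo) transition state.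

Key step: step 13

Remark: the ring closure is assumed to take the net syn‑SN2′ course (oxygen delivered to the alkene face that carries the allylic hydroxyl) known for aliphatic hydroxy nucleophiles; on that basis the 5R carbinol is required, and an anti course would only call for the enantiomeric CBS catalyst in step 11.

**Route**

Step 1
Reactants: 1 (2E,6E)-farnesol
Product: 2 (3R,7R)-3,7,11-trimethyldodecan-1-ol
Conditions: [Ir(cod)(L*)]BArF (1 mol%, L* = chiral pyridine–phosphinite N,P ligand, enantiomer giving 3R,7R), H2 (50 bar), CH2Cl2, rt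
Reagents that add atoms: none
Why: Ir–N,P‑catalysed asymmetric hydrogenation of trisubstituted alkenes, within known scope for acyclic terpenoid alcohols, should reduce all three alkenes and set C3 and C7 (both R) by catalyst control of the 2E and 6E alkene faces, the 10,11‑alkene becoming the achiral isopropyl end.

Step 2
Reactants: 2 (3R,7R)-3,7,11-trimethyldodecan-1-ol
Product: 4 (3R,7R)-3,7,11-trimethyldodecanoic acid, via C15 aldehyde 3 (not isolated)
Conditions: TEMPO (0.2 equiv), PhI(OAc)2 (2.2 equiv), MeCN/H2O 1:1, rt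
Reagents that add atoms: water, O
Why: Nitroxyl‑catalysed oxidation of a primary alcohol through the aldehyde hydrate to the acid should leave the β‑ and remote methyl stereocentres untouched, since neither is α to the carbonyl.

Step 3
Reactants: 4 (3R,7R)-3,7,11-trimethyldodecanoic acid
Product: 6 (3R,7R)-N-methoxy-N,3,7,11-tetramethyldodecanamide, via acyl imidazole 5 (not isolated)
Conditions: 1,1'-carbonyldiimidazole, CH2Cl2, rt; then MeNHOMe·HCl, rt
Reagents that add atoms: N,O-dimethylhydroxylamine hydrochloride, CNOC.Cl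
Why: Weinreb amide formation by carboxyl activation as the acyl imidazole and aminolysis is routine and does not touch the stereocentres.

Step 4
Reactants: 7 2,5-dimethylbenzene-1,4-diol; 8 acrylic acid
Product: 10 6-hydroxy-5,8-dimethylchroman-2-one, via hydroxy acid 9 (not isolated)
Conditions: Amberlyst-15, toluene, reflux (Dean–Stark), 7 in twofold excess (surplus recovered)
Reagents that add atoms: none
Why: Acid‑catalysed Friedel–Crafts conjugate alkylation ortho to OH followed by lactonisation with loss of water (dihydrocoumarin synthesis) forms C4a–C4 and differentiates the two oxygens; the two free ring positions of 7 are equivalent, so only one regioisomer can form, and the excess of 7 should suppress a second annulation.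

Step 5
Reactants: 10 6-hydroxy-5,8-dimethylchroman-2-one
Product: 11 6-(benzyloxy)-5,8-dimethylchroman-2-one
Conditions: BnBr, K2CO3, acetone, reflux
Reagents that add atoms: benzyl bromide, BrCc1ccccc1
Why: Williamson O‑benzylation of the only free phenol under mild carbonate conditions should leave the aryl lactone closed.

Step 6
Reactants: 11 6-(benzyloxy)-5,8-dimethylchroman-2-one
Product: 12 6-(benzyloxy)-5,8-dimethylchroman-2-ol
Conditions: DIBAL-H (1.1 equiv), CH2Cl2, −78 °C; Rochelle salt work-up
Reagents that add atoms: none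
Why: Half‑reduction of a lactone with DIBAL‑H at low temperature stops at the aluminium lactolate and gives the lactol on work‑up.

Step 7
Reactants: 12 6-(benzyloxy)-5,8-dimethylchroman-2-ol
Product: 14 4-(benzyloxy)-2-(but-3-yn-1-yl)-3,6-dimethylphenol, via open-chain hydroxy aldehyde 13 (not isolated)
Conditions: dimethyl (1-diazo-2-oxopropyl)phosphonate, K2CO3, MeOH, 0 °C to rt
Reagents that add atoms: dimethyl (1-diazo-2-oxopropyl)phosphonate, CC(=O)C(=[N+]=[N-])P(=O)(OC)OC
Why: Seyferth–Gilbert homologation under Ohira–Bestmann conditions acts on the aldehyde tautomer of the lactol, adds the alkyne terminus carbon and frees the phenol that becomes O1.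

Step 8
Reactants: 14 4-(benzyloxy)-2-(but-3-yn-1-yl)-3,6-dimethylphenol
Product: 15 TBS ether of 14
Conditions: TBSCl, imidazole, DMF, 40 °C
Reagents that add atoms: tert-butyldimethylsilyl chloride, CC(C)(C)[Si](C)(C)Cl
Why: Silylation of the hindered phenol masks the acidic OH for the organometallic steps and prevents oxa‑Michael addition to the later enone.

Step 9
Reactants: 15 TBS-protected butynyl arene
Product: 17 TBS-protected (E)-4-iodo-3-methylbut-3-enyl arene, via alkenylalane 16 (not isolated)
Conditions: Me3Al (2.5 equiv), Cp2ZrCl2 (0.25 equiv), CH2Cl2, 0 °C to rt; then I2, THF, −30 to 0 °C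
Reagents that add atoms: trimethylaluminium, C[Al](C)C; iodine, II
Why: Negishi Zr‑catalysed methylalumination of a terminal alkyne is syn and puts methyl on the internal carbon, and iodinolysis of the C–Al bond with retention gives the E‑iodoalkene, which fixes the alkene geometry on which the chirality transfer depends.

Step 10
Reactants: 17 TBS-protected (E)-iodoalkene; 6 (3R,7R)-N-methoxy-N,3,7,11-tetramethyldodecanamide
Product: 19 (3E,7R,11R)-enone, via alkenyllithium 18 (not isolated)
Conditions: t-BuLi (2.05 equiv), Et2O, −78 °C; then 6, −78 to 0 °C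
Reagents that add atoms: none
Why: Iodine–lithium exchange proceeds with retention of alkene geometry and the alkenyllithium acylates the Weinreb amide once through the chelated tetrahedral intermediate, joining arene and chain at C1′–C2′ as the E‑enone.

Step 11
Reactants: 19 (3E,7R,11R)-enone
Product: 20 (3E,5R,7R,11R)-allylic alcohol (TBS ether)
Conditions: (S)-2-methyl-CBS-oxazaborolidine (0.2 equiv), catecholborane (1.5 equiv), toluene, −78 °C
Reagents that add atoms: none
Why: Corey–Bakshi–Shibata reduction, in which the β,β‑disubstituted alkenyl group acts as the large and the chain CH2 as the small substituent, should give the 5R alcohol with the (S)‑catalyst by 1,2‑reduction only.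

Step 12
Reactants: 20 (3E,5R,7R,11R)-allylic alcohol (TBS ether)
Product: 21 4-(benzyloxy)-2-[(3E,5R,7R,11R)-5-hydroxy-3,7,11,15-tetramethylhexadec-3-en-1-yl]-3,6-dimethylphenol
Conditions: TBAF, THF, 0 °C
Reagents that add atoms: none
Why: Fluoride cleaves the aryl silyl ether selectively, the benzyl ether, allylic alcohol and alkene being inert.

Step 13
Reactants: 21 4-(benzyloxy)-2-[(3E,5R,7R,11R)-5-hydroxy-3,7,11,15-tetramethylhexadec-3-en-1-yl]-3,6-dimethylphenol
Product: 22 (2S)-6-(benzyloxy)-2,5,8-trimethyl-2-[(1E,4R,8R)-4,8,12-trimethyltridec-1-en-1-yl]chromane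
Conditions: PdCl2(MeCN)2 (10 mol%), THF, 0 °C
Reagents that add atoms: none
Why: Proposed new method: PdCl2(MeCN)2 binds the C3=C4 alkene of 21 (C2=C1′ of the target) on the face that carries the allylic hydroxyl, the phenol oxygen adds to the fully substituted alkene carbon on that same face (syn‑oxypalladation), and syn‑β‑hydroxide elimination releases water and Pd(II), a net syn‑SN2′ cyclodehydration. The closest known reaction type is the Pd(II)‑catalysed 1,3‑chirality‑transfer cyclisation of hydroxy‑tethered secondary allylic alcohols to 2‑alkenyl tetrahydropyrans, and Pd(II)‑catalysed SN2′ closures of phenols onto allylic electrophiles to 2‑vinylchromans are also known; new here is a phenol adding to a trisubstituted alkene so that an O‑bearing quaternary carbon forms under substrate control. The pyran ring closes 6‑exo‑trig by O1–C2 bond formation. C2 is controlled by the C5 carbinol (C2′): A(1,3) strain with the alkene methyl holds the carbinol C–H in the alkene plane, so OH and C6 lie on opposite faces, and delivery of O1 to the hydroxyl face of the E‑alkene from the 5R alcohol gives 2S in 22 (the spatial arrangement of 2R in the target) and the E‑C1′=C2′ alkene. The step needs stereospecific reaction through this one conformer without ionisation to a free allyl cation, which the non‑acidic conditions at 0 °C and the A(1,3)‑locked E‑alkene should secure; regiochemistry is fixed because only the six‑membered ring is within reach.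

Step 14
Reactants: 22 (2S)-6-(benzyloxy)-2,5,8-trimethyl-2-[(1E,4R,8R)-4,8,12-trimethyltridec-1-en-1-yl]chromane
Product: 23 beta-tocopherol
Conditions: H2 (1 atm), 10% Pd/C, EtOAc, rt
Reagents that add atoms: none
Why: Heterogeneous hydrogenation saturates the unhindered disubstituted C1′=C2′ alkene and hydrogenolyses the benzyl ether in one operation, a known outcome for 2‑alkenyl‑6‑benzyloxychromans, and forms or touches no stereocentre.

**Compound list**

1 | (2E,6E)-3,7,11-trimethyldodeca-2,6,10-trien-1-ol (farnesol) | CC(C)=CCC/C(C)=C/CC/C(C)=C/CO | starting material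
2 | (3R,7R)-3,7,11-trimethyldodecan-1-ol | OCC[C@H](C)CCC[C@H](C)CCCC(C)C | intermediate
3 | (3R,7R)-3,7,11-trimethyldodecanal | O=CC[C@H](C)CCC[C@H](C)CCCC(C)C | intermediate (not isolated)
4 | (3R,7R)-3,7,11-trimethyldodecanoic acid | OC(=O)C[C@H](C)CCC[C@H](C)CCCC(C)C | intermediate
5 | 1-[(3R,7R)-3,7,11-trimethyldodecanoyl]-1H-imidazole | O=C(C[C@H](C)CCC[C@H](C)CCCC(C)C)n1ccnc1 | intermediate (not isolated)
6 | (3R,7R)-N-methoxy-N,3,7,11-tetramethyldodecanamide | CON(C)C(=O)C[C@H](C)CCC[C@H](C)CCCC(C)C | intermediate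
7 | 2,5-dimethylbenzene-1,4-diol (2,5-dimethylhydroquinone) | Cc1cc(O)c(C)cc1O | starting material
8 | acrylic acid | C=CC(=O)O | starting material
9 | 3-(2,5-dihydroxy-3,6-dimethylphenyl)propanoic acid | OC(=O)CCc1c(O)c(C)cc(O)c1C | intermediate (not isolated)
10 | 6-hydroxy-5,8-dimethylchroman-2-one | O=C1CCc2c(C)c(O)cc(C)c2O1 | intermediate
11 | 6-(benzyloxy)-5,8-dimethylchroman-2-one | O=C1CCc2c(C)c(OCc3ccccc3)cc(C)c2O1 | intermediate
12 | 6-(benzyloxy)-5,8-dimethylchroman-2-ol (lactol, both C2 configurations) | OC1CCc2c(C)c(OCc3ccccc3)cc(C)c2O1 | intermediate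
13 | 3-[3-(benzyloxy)-6-hydroxy-2,5-dimethylphenyl]propanal | O=CCCc1c(C)c(OCc2ccccc2)cc(C)c1O | intermediate (not isolated)
14 | 4-(benzyloxy)-2-(but-3-yn-1-yl)-3,6-dimethylphenol | Oc1c(C)cc(OCc2ccccc2)c(C)c1CCC#C | intermediate
15 | [4-(benzyloxy)-2-(but-3-yn-1-yl)-3,6-dimethylphenoxy](tert-butyl)dimethylsilane | CC(C)(C)[Si](C)(C)Oc1c(C)cc(OCc2ccccc2)c(C)c1CCC#C | intermediate
16 | {(1E)-4-[3-(benzyloxy)-6-(tert-butyldimethylsilyloxy)-2,5-dimethylphenyl]-2-methylbut-1-en-1-yl}dimethylalane | CC(C)(C)[Si](C)(C)Oc1c(C)cc(OCc2ccccc2)c(C)c1CC/C(C)=C/[Al](C)C | intermediate (not isolated)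
17 | {4-(benzyloxy)-2-[(3E)-4-iodo-3-methylbut-3-en-1-yl]-3,6-dimethylphenoxy}(tert-butyl)dimethylsilane | CC(C)(C)[Si](C)(C)Oc1c(C)cc(OCc2ccccc2)c(C)c1CC/C(C)=C/I | intermediate
18 | {(1E)-4-[3-(benzyloxy)-6-(tert-butyldimethylsilyloxy)-2,5-dimethylphenyl]-2-methylbut-1-en-1-yl}lithium | CC(C)(C)[Si](C)(C)Oc1c(C)cc(OCc2ccccc2)c(C)c1CC/C(C)=C/[Li] | intermediate (not isolated)
19 | (3E,7R,11R)-1-[3-(benzyloxy)-6-(tert-butyldimethylsilyloxy)-2,5-dimethylphenyl]-3,7,11,15-tetramethylhexadec-3-en-5-one | CC(C)(C)[Si](C)(C)Oc1c(C)cc(OCc2ccccc2)c(C)c1CC/C(C)=C/C(=O)C[C@H](C)CCC[C@H](C)CCCC(C)C | intermediate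
20 | (3E,5R,7R,11R)-1-[3-(benzyloxy)-6-(tert-butyldimethylsilyloxy)-2,5-dimethylphenyl]-3,7,11,15-tetramethylhexadec-3-en-5-ol | CC(C)(C)[Si](C)(C)Oc1c(C)cc(OCc2ccccc2)c(C)c1CC/C(C)=C/[C@H](O)C[C@H](C)CCC[C@H](C)CCCC(C)C | intermediate
21 | 4-(benzyloxy)-2-[(3E,5R,7R,11R)-5-hydroxy-3,7,11,15-tetramethylhexadec-3-en-1-yl]-3,6-dimethylphenol | Oc1c(C)cc(OCc2ccccc2)c(C)c1CC/C(C)=C/[C@H](O)C[C@H](C)CCC[C@H](C)CCCC(C)C | intermediate
22 | (2S)-6-(benzyloxy)-2,5,8-trimethyl-2-[(1E,4R,8R)-4,8,12-trimethyltridec-1-en-1-yl]chromane | Cc1cc(OCc2ccccc2)c(C)c2c1O[C@](C)(/C=C/C[C@H](C)CCC[C@H](C)CCCC(C)C)CC2 | intermediate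
23 | (2R)-2,5,8-trimethyl-2-[(4R,8R)-4,8,12-trimethyltridecyl]chroman-6-ol (beta-tocopherol) | Cc1cc(O)c(C)c2c1O[C@](C)(CCC[C@H](C)CCC[C@H](C)CCCC(C)C)CC2 | target

**Step count and risks**

Total step count: 14. Longest linear sequence: 11 steps (steps 4–14, from 7).

Steps most likely to fail:

1. Step 13 (proposed new method). Pd(II) may act as a Lewis acid and ionise the allylic alcohol to a free allyl cation before the C–O bond forms, which would erase the chirality transfer; the σ‑alkylpalladium may also lose β‑hydride instead of β‑hydroxide and give a ketone. The fallback uses known chemistry, sets out from 15 (and from 2 for the chain) and returns at 23. Methylalumination of 15 as in step 9, then n‑BuLi and paraformaldehyde, gives the primary allylic alcohol F1. Methyl chloroformate/pyridine gives the allyl methyl carbonate F2, and acetic‑acid‑buffered TBAF frees the phenol carbonate F3. Pd(0)‑catalysed asymmetric allylic etherification (Tsuji–Trost type, Pd2(dba)3 with the C2‑symmetric trans‑1,2‑diaminocyclohexane bis(2‑diphenylphosphinobenzamide) ligand in the enantiomer giving 2S, AcOH, CH2Cl2) closes the ring under catalyst control to the vinylchroman F4. Lemieux–Johnson cleavage (OsO4 cat., NaIO4) gives the chroman aldehyde F5. In parallel, 2 is converted by the Appel reaction to the bromide F6 and with PPh3 to the phosphonium salt F7. Wittig olefination of F5 with the ylide of F7 (NaHMDS, THF) gives the Z‑alkene F8, which the conditions of step 14 convert to 23.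

2. Step 11. Facial discrimination between the alkenyl and CH2 flanks of the ketone may be insufficient, and the minor carbinol would be carried through as the C2 epimer, which cannot be removed later. The fallback sets out from 15 and 6 and returns at 20. Deprotonation of 15 (n‑BuLi, THF, −78 °C) and acylation with 6 gives the ynone F9. Noyori transfer hydrogenation (RuCl(p‑cymene)(TsDPEN), enantiomer giving 5R, i‑PrOH) gives the propargylic alcohol F10, for which alkynyl/alkyl discrimination is large. Hydroxyl‑directed trans‑hydroalumination with Red‑Al and iodinolysis gives the Z‑iodoalkenol F11, and Me2CuLi replaces iodine by methyl with retention to give 20.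

3. Step 4. The lactone may undergo a second annulation at the remaining free ring position, and the hydroquinone may be air‑oxidised under hot acidic conditions. The fallback sets out from 7 and returns at 11. Monobenzylation of 7 (BnBr 1 equiv, K2CO3, excess 7) gives the monobenzyl ether F12, which leaves a single position ortho to a free OH. Pd(OAc)2/HCO2H‑mediated hydroarylation–lactonisation with ethyl propiolate gives the coumarin F13. Copper hydride conjugate reduction ([(Ph3P)CuH]6 or CuCl/PPh3/PMHS) gives 11.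

Further compounds
F1 | step 13 | (2E)-5-[3-(benzyloxy)-6-(tert-butyldimethylsilyloxy)-2,5-dimethylphenyl]-3-methylpent-2-en-1-ol | CC(C)(C)[Si](C)(C)Oc1c(C)cc(OCc2ccccc2)c(C)c1CC/C(C)=C/CO
F2 | step 13 | (2E)-5-[3-(benzyloxy)-6-(tert-butyldimethylsilyloxy)-2,5-dimethylphenyl]-3-methylpent-2-en-1-yl methyl carbonate | CC(C)(C)[Si](C)(C)Oc1c(C)cc(OCc2ccccc2)c(C)c1CC/C(C)=C/COC(=O)OC
F3 | step 13 | (2E)-5-[3-(benzyloxy)-6-hydroxy-2,5-dimethylphenyl]-3-methylpent-2-en-1-yl methyl carbonate | Oc1c(C)cc(OCc2ccccc2)c(C)c1CC/C(C)=C/COC(=O)OC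
F4 | step 13 | (2S)-6-(benzyloxy)-2-ethenyl-2,5,8-trimethylchromane | Cc1cc(OCc2ccccc2)c(C)c2c1O[C@](C)(C=C)CC2
F5 | step 13 | (2S)-6-(benzyloxy)-2,5,8-trimethylchromane-2-carbaldehyde | Cc1cc(OCc2ccccc2)c(C)c2c1O[C@](C)(C=O)CC2
F6 | step 13 | (3R,7R)-1-bromo-3,7,11-trimethyldodecane | BrCC[C@H](C)CCC[C@H](C)CCCC(C)C
F7 | step 13 | [(3R,7R)-3,7,11-trimethyldodecyl]triphenylphosphonium bromide | [Br-].c1ccccc1[P+](c1ccccc1)(c1ccccc1)CC[C@H](C)CCC[C@H](C)CCCC(C)C
F8 | step 13 | (2S)-6-(benzyloxy)-2,5,8-trimethyl-2-[(1Z,4R,8R)-4,8,12-trimethyltridec-1-en-1-yl]chromane | Cc1cc(OCc2ccccc2)c(C)c2c1O[C@](C)(/C=C\C[C@H](C)CCC[C@H](C)CCCC(C)C)CC2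
F9 | step 11 | (7R,11R)-1-[3-(benzyloxy)-6-(tert-butyldimethylsilyloxy)-2,5-dimethylphenyl]-7,11,15-trimethylhexadec-3-yn-5-one | CC(C)(C)[Si](C)(C)Oc1c(C)cc(OCc2ccccc2)c(C)c1CCC#CC(=O)C[C@H](C)CCC[C@H](C)CCCC(C)C
F10 | step 11 | (5R,7R,11R)-1-[3-(benzyloxy)-6-(tert-butyldimethylsilyloxy)-2,5-dimethylphenyl]-7,11,15-trimethylhexadec-3-yn-5-ol | CC(C)(C)[Si](C)(C)Oc1c(C)cc(OCc2ccccc2)c(C)c1CCC#C[C@H](O)C[C@H](C)CCC[C@H](C)CCCC(C)C
F11 | step 11 | (3Z,5R,7R,11R)-1-[3-(benzyloxy)-6-(tert-butyldimethylsilyloxy)-2,5-dimethylphenyl]-3-iodo-7,11,15-trimethylhexadec-3-en-5-ol | CC(C)(C)[Si](C)(C)Oc1c(C)cc(OCc2ccccc2)c(C)c1CC/C(I)=C/[C@H](O)C[C@H](C)CCC[C@H](C)CCCC(C)C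
F12 | step 4 | 4-(benzyloxy)-2,5-dimethylphenol | Cc1cc(OCc2ccccc2)c(C)cc1O
F13 | step 4 | 6-(benzyloxy)-5,8-dimethyl-2H-chromen-2-one | O=C1C=Cc2c(C)c(OCc3ccccc3)cc(C)c2O1
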